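## Retrosynthetic overview
1. Unmask C1=O from a dimethyl ketal and cut C4–C1' (1,2-addition). This gives (S)-5-hydroxy-4,4-dimethoxycyclohex-2-enone and (Z)-heptadec-10-enylmagnesium bromide. Seen from the free ketone, the future C6 hydroxyl is a β-hydroxyl.
2. The β-hydroxy enone comes from Cα–O reductive opening of an α,β-epoxy ketone. The key C–O disconnection is a catalytic enantioselective nucleophilic epoxidation of achiral p-benzoquinone dimethyl monoketal. It sets C6, and C6 then controls C4.
3. The side chain comes from Z-selective cross metathesis of 11-bromoundec-1-ene with oct-1-ene.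
4. Rings: the carbocycle is bought intact. The only ring made is the oxirane (step 2), which is opened again in step 3.

Assumption: the sense of induction of the new catalyst in step 2 cannot be predicted with certainty, so the salt, quinine- or quinidine-derived, is taken to be the pseudo-enantiomer that delivers 5 (checked by Mosher analysis of 6).

## Route

Step 1
Reactants: 1 11-bromoundec-1-ene; 2 oct-1-ene
Product: 3 (7Z)-17-bromoheptadec-7-ene
Conditions: 2 (4 equiv), Ru(NO3)(=CH-C6H4-2-OiPr)(C,C-chelating NHC) [NHC = 1-(2,6-diisopropylphenyl)-3-(adamant-1-yl, metalated at C2)imidazolidin-2-ylidene; cyclometalated Z-selective Grubbs catalyst] (1 mol %), THF, 35 °C, static vacuum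
Reagents that add atoms: none
Why: Z-selective olefin cross metathesis, in which the metallacyclobutane forms side-bound under the bulky N-aryl group so both alkyl groups point away from it and the cis alkene (about 95% Z) is released, while loss of ethene and the excess of cheap 2 favour the cross product and the primary bromide is inert.

Step 2
Reactants: 4 4,4-dimethoxycyclohexa-2,5-dien-1-one
Product: 5 (1R,6S)-5,5-dimethoxy-7-oxabicyclo[4.1.0]hept-3-en-2-one
Conditions: tBuOOH (5.5 M in decane, 1.05 equiv), N-[3,5-bis(trifluoromethyl)benzyl] quaternary bromide of 9-deoxy-9-epi-9-{3-[3,5-bis(trifluoromethyl)phenyl]ureido}dihydroquinine or -dihydroquinidine (5 mol %, whichever series gives 1R,6S), Cs2CO3 (30 mol %), toluene, −20 °C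
Reagents that add atoms: tert-butyl hydroperoxide, CC(C)(C)OO
Why: Proposed new method: enantioselective Weitz-Scheffer epoxidation of the unsubstituted, C2v-symmetric quinone monoketal by a bifunctional urea-quaternary ammonium phase-transfer catalyst, a catalyst-substrate pairing not yet described to my knowledge; Cs2CO3 generates tBuOO−, which enters toluene as a tight ion pair with the chiral ammonium centre while the urea N–H bonds clamp the dienone carbonyl (and then the developing enolate), so the peroxide reaches only the β-carbon lying under the ammonium on one ring face; this conjugate C–O bond formation is enantio-determining, and fast 3-exo-tet closure of the enolate onto the peroxide oxygen with loss of tBuO− makes it irreversible and gives the necessarily cis-fused oxirane (both new stereocentres, 1R,6S); the two alkenes are homotopic through the C2 axis and only their faces are enantiotopic, so the catalyst has to fix only the relative position of its two binding sites, the flanking ketal methoxy groups sharpen the steric difference, and 1.05 equiv of oxidant limits bis-epoxide; closest known reaction type: cinchona ammonium salt catalysed phase-transfer epoxidation of chalcones, 2-substituted naphthoquinones and ring-substituted quinone monoketals with hydroperoxides or hypochlorite.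

Step 3
Reactants: 5 (1R,6S)-5,5-dimethoxy-7-oxabicyclo[4.1.0]hept-3-en-2-one
Product: 6 (5S)-5-hydroxy-4,4-dimethoxycyclohex-2-en-1-one
Conditions: PhSeSePh (1.5 equiv), NaBH4 (3 equiv), EtOH, 0 °C; then AcOH (3 equiv), 5, 0 °C, 20 min; air, neutral work-up
Reagents that add atoms: none
Why: Miyashita organoselenium reduction of an α,β-epoxy ketone, in which PhSe− opens the oxirane by SN2 attack at the carbonyl-activated Cα and a second PhSe− removes selenium to give an enolate that AcOH protonates, so only the Cα–O bond is cut and the Cβ–O stereocentre (future C6) is untouched, no free hydride remains to reduce the enone, and the buffered medium spares the ketal and suppresses β-elimination.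

Step 4
Reactants: 3 (7Z)-17-bromoheptadec-7-ene; 6 (5S)-5-hydroxy-4,4-dimethoxycyclohex-2-en-1-one
Product: 10 (4R,6S)-4-[(10Z)-heptadec-10-en-1-yl]-4,6-dihydroxycyclohex-2-en-1-one, via Grignard reagent 7 (not isolated), via magnesium alkoxide 8 (not isolated), via diol ketal 9 (not isolated)
Conditions: 3 (2.4 equiv), Mg, THF, 40 °C; 6, LaCl3·2LiCl (1.1 equiv), THF, −78 to −40 °C; then 1 M aq HCl, 0 °C, 45 min
Reagents that add atoms: water, O
Why: Grignard formation, LaCl3·2LiCl-promoted Grignard 1,2-addition and acid ketal hydrolysis, in which the first equivalent of 7 deprotonates the OH, the second adds 1,2 to the Lewis-acid-activated carbonyl on the face anti to the C5 alkoxide (axial attack on the half-chair with the alkoxide pseudo-equatorial, as with 5-substituted cyclohexenones such as carvone) so the new tertiary OH is cis to the C5 oxygen (4R in 10, minor epimer removed by chromatography), and dilute HCl hydrolyses the allylic dimethyl ketal through its allyl-stabilised oxocarbenium ion faster than the tertiary allylic alcohol ionises.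

## Compound list
1 | 11-bromoundec-1-ene | C=CCCCCCCCCCBr | starting material
2 | oct-1-ene | C=CCCCCCC | starting material
3 | (7Z)-17-bromoheptadec-7-ene | CCCCCC/C=C\CCCCCCCCCBr | intermediate
4 | 4,4-dimethoxycyclohexa-2,5-dien-1-one | COC1(OC)C=CC(=O)C=C1 | starting material
5 | (1R,6S)-5,5-dimethoxy-7-oxabicyclo[4.1.0]hept-3-en-2-one | O=C1C=CC(OC)(OC)[C@H]2O[C@H]21 | intermediate
6 | (5S)-5-hydroxy-4,4-dimethoxycyclohex-2-en-1-one | O=C1C=CC(OC)(OC)[C@@H](O)C1 | intermediate
7 | (10Z)-heptadec-10-en-1-ylmagnesium bromide | CCCCCC/C=C\CCCCCCCCC[Mg]Br | intermediate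
8 | bromomagnesium (1S)-6,6-dimethoxy-3-oxocyclohex-4-en-1-olate | O=C1C=CC(OC)(OC)[C@@H](O[Mg]Br)C1 | intermediate
9 | (1R,5S)-1-[(10Z)-heptadec-10-en-1-yl]-4,4-dimethoxycyclohex-2-ene-1,5-diol | CCCCCC/C=C\CCCCCCCCC[C@]1(O)C=CC(OC)(OC)[C@@H](O)C1 | intermediate
10 | (4R,6S)-4-[(10Z)-heptadec-10-en-1-yl]-4,6-dihydroxycyclohex-2-en-1-one | CCCCCC/C=C\CCCCCCCCC[C@]1(O)C=CC(=O)[C@@H](O)C1 | target

## Step count and risks
Total step count: 4. Longest linear sequence: 3 (4 → 5 → 6 → 10). Step 1 feeds in at step 4.

**Step 2 (the proposed new step).** Compound 4 is small and flat, so the ee may be modest, and some bis-epoxide may form.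
- The fallback uses known chemistry, sets out from 4 and comes back at 6.
- Epoxidise 4 with 30% H2O2 and NaOH in THF–water at 0 °C to racemic 5,5-dimethoxy-7-oxabicyclo[4.1.0]hept-3-en-2-one F1.
- Reduce it as in step 3 to racemic 5-hydroxy-4,4-dimethoxycyclohex-2-en-1-one F2.
- Resolve F2 kinetically with Candida antarctica lipase B and vinyl acetate in tBuOMe at 30 °C to about 52% conversion.
- By the Kazlauskas rule the R alcohol is acetylated to (1R)-6,6-dimethoxy-3-oxocyclohex-4-en-1-yl acetate F3, which is removed by chromatography. The unreacted S alcohol is 6.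

**Step 4.** Three things can go wrong:
- Facial selectivity with the free alkoxide may be only moderate.
- Enolisation with β-elimination back to 4 is possible.
- Compound 10 can dehydrate to the catechol if the acid contact is too long.

The fallback sets out from 6 (with 7 made as before) and comes back at 10.
- Silylate 6 (TBSCl, imidazole, DMF) to (5S)-5-[(tert-butyldimethylsilyl)oxy]-4,4-dimethoxycyclohex-2-en-1-one F4. Its bulky ether shields one face and needs no sacrificial nucleophile.
- Add 7 (1.3 equiv, LaCl3·2LiCl, THF, −78 °C) and quench with aq NH4Cl.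
- Isolate (1R,5S)-5-[(tert-butyldimethylsilyl)oxy]-1-[(10Z)-heptadec-10-en-1-yl]-4,4-dimethoxycyclohex-2-en-1-ol F5, removing the C1 epimer by chromatography.
- Cleave the silyl ether and the ketal together with aq HF in MeCN at 0 °C to reach 10.

**Step 1.** The product distribution is statistical, and any E isomer cannot be removed later.
- The fallback sets out from 1 and comes back at 3.
- Ozonise 1 (O3, CH2Cl2, −78 °C, then PPh3) to 10-bromodecanal F6.
- Couple it in a salt-free Z-selective Wittig reaction with the ylide from heptyltriphenylphosphonium bromide and NaN(SiMe3)2 (THF, −78 °C) to give 3 (Z:E at least 95:5).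

Further compounds
F1 | step 2 | racemic 5,5-dimethoxy-7-oxabicyclo[4.1.0]hept-3-en-2-one | O=C1C=CC(OC)(OC)C2OC12
F2 | step 2 | racemic 5-hydroxy-4,4-dimethoxycyclohex-2-en-1-one | O=C1C=CC(OC)(OC)C(O)C1
F3 | step 2 | (1R)-6,6-dimethoxy-3-oxocyclohex-4-en-1-yl acetate | O=C1C=CC(OC)(OC)[C@H](OC(C)=O)C1
F4 | step 4 | (5S)-5-[(tert-butyldimethylsilyl)oxy]-4,4-dimethoxycyclohex-2-en-1-one | O=C1C=CC(OC)(OC)[C@@H](O[Si](C)(C)C(C)(C)C)C1
F5 | step 4 | (1R,5S)-5-[(tert-butyldimethylsilyl)oxy]-1-[(10Z)-heptadec-10-en-1-yl]-4,4-dimethoxycyclohex-2-en-1-ol | CCCCCC/C=C\CCCCCCCCC[C@]1(O)C=CC(OC)(OC)[C@@H](O[Si](C)(C)C(C)(C)C)C1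
F6 | step 1 | 10-bromodecanal | O=CCCCCCCCCCBr
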